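**Remark on the chemistry:** target 23 has no stereocentre. Compounds 16 and 18–20 form as racemates, and their stereocentres disappear on aromatization, so no enantiocontrol is planned.

## Analysis of the target

Target 23 is an achiral diaryl ether of two benzene rings, each carrying one methyl, one isopropyl and one methoxy group. Ring A (C1 OCH3, C2 H, C3 isopropyl, C4 O-aryl, C5 H, C6 CH3) is 1,2,4,5-tetrasubstituted. Ring B is pentasubstituted: ether oxygen at C1', free OH at C2', isopropyl at C3', OCH3 at C5', CH3 at C6'. There is no stereocentre, so the stereocentres made on the way matter only as intermediates. The sensitive sites are the free ring B phenol, which is ortho to one oxygen and para to another and so is easily oxidized to quinoid products, and the two electron-rich rings. The hard part is the central C–O–C unit: the ring B carbon bearing the ether oxygen is flanked by OH and CH3 and the ring A carbon by isopropyl, so a direct aryl C–O coupling would join two hindered, electron-rich partners. The three oxygens of ring B must also be told apart. The strategy rests on ring A: its two oxygens (C1 OCH3 and C4 O-aryl) are para to each other, which is the pattern a 2-oxygenated diene and an acceptor-substituted alkene produce in a (4+2) cycloaddition.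

## Retrosynthetic reasoning

**23 ⇒ 22.** The last bond formed is the O–H of the ring B phenol, released from the methoxymethyl acetal of 22. The phenol is the most oxidizable site and stays masked through all basic and oxidative operations. The acetal also directs the metalation that installs the neighbouring oxygen, and it tolerates base, titanium reagents, heat and a quinone oxidant. The forward step only has to cleave an aryl acetal beside a diaryl ether and two methyl ethers.

**22 ⇒ 21 ⇒ 20.** The C1–OCH3 bond of ring A is cut to phenol 21, and 21 is traced to cyclohexenone 20 by returning two hydrogens to ring A. Ketone 20 already has every carbon and both oxygens of ring A in place and is one unsaturation short of a phenol. The forward dehydrogenation must stop at the phenol. The methylation then needs no selectivity, because the ring B oxygen is still an acetal.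

**20 ⇒ 18 (through nitronate 19).** The C1 carbonyl is exchanged for a nitro group on sp3 carbon. The nitro group is what activates the alkene for the cycloaddition and fixes its orientation, so it acts as a ketene equivalent. The forward Nef reaction must run in base, because the tetrasubstituted aryl enol ether C3=C4 would not survive the aqueous mineral acid of the classical procedure.

**18 ⇒ 13 + 17.** Ring A bonds C1–C2 and C5–C6 are cut, giving the 2-aryloxy-3-isopropylbutadiene 13 and (E)-1-nitropropene 17. These two bonds are chosen because the cut puts the donor oxygen on C2 of a diene and the acceptor para to it. No other pair of ring bonds lets one polar substituent on each partner control the orientation. The diaryl ether C–O bond is deliberately not cut, since it would have to be re-formed between two hindered, electron-rich arenes. The forward reaction must give para regiochemistry, which is the only selectivity that survives to the target.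

**13 ⇒ 12 ⇒ 7 + 10 (through acid chloride 11).** The C4=C5 methylene of the diene is removed to give aryl ester 12, and the ester C–O bond is cut to phenol 7 and acid 10. The future ether oxygen is thus attached by acylation of a phenol, which works even on a 2,6-disubstituted phenol. The carbonyl carbon becomes C4 of ring A. The forward methylenation has to convert a conjugated aryl ester into an acid-labile enol ether without acid.

**7 ⇒ 4 (through 5 and 6) ⇒ 3 ⇒ 2 ⇒ 1.** The C1'–O bond of ring B is cut back to a C–H bond of 4, the C5'–OCH3 bond to the C–Br bond of 3, the acetal to phenol 2, and the bromine to thymol 1. Thymol supplies ring B with its methyl, isopropyl and first oxygen already in the right relation. Its free para position takes the second oxygen, and the only free position ortho to the protected oxygen takes the third. The forward steps need para-selective bromination and ortho-selective metalation.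

**10 ⇒ 9 ⇒ 8 and 17 ⇒ 16 ⇒ 14 + 15.** The methylidene of acid 10 is cut to malonic acid 9 and on to diester 8. The C=C bond of 17 is cut through nitro alcohol 16 to nitromethane 14 and acetaldehyde 15. Both branches are two conventional steps from bulk chemicals.

## Alternatives that were turned down

**Alternative 1:** Ring B's C5'–OCH3 bond is disconnected last. A finished diaryl ether without that oxygen, 2-[4-methoxy-5-methyl-2-(propan-2-yl)phenoxy]-3-methyl-6-(propan-2-yl)phenol A2, would be oxidized at an anode in the alcohol that supplies the methoxy groups. The phenol is oxidized twice at its free para position, giving the para-quinone monoketal A1, which a mild reductant returns to the para-methoxyphenol 23.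
- For it: it is short and convergent, it installs the last oxygen on an otherwise complete skeleton, and the para position is the only open site of the phenol ring.
- Against it: A2 must first be made by the hindered aryl C–O coupling that is the central difficulty of the target. Ring A of A2 is a dialkyl hydroquinone diether and is itself readily oxidized at an anode, so chemoselectivity depends on holding the potential in a narrow window. Ipso attack at the aryloxy-bearing carbon would expel ring A.
- Comparison: on step count Alternative 1 is clearly better. The chosen route trades that for never needing an aryl–oxygen coupling and never exposing the complete electron-rich biaryl ether to an oxidation that must discriminate between its two rings.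

**Alternative 2:** Ring B is disconnected at C4–C5 and traced to the 4-alkenyl-4-silyloxycyclobutenone A4, which carries the ring A aryloxy group on its enone carbon. On heating, A4 opens to a dienylketene that closes and tautomerizes to the hydroquinone derivative A3, with one oxygen free and the other silylated. Methylation of the free OH and desilylation would give 23.
- For it: this is the strongest of the alternatives on differentiating the ring B oxygens. The two para oxygens emerge already distinguished and the pentasubstituted ring forms in one regiodefined step with no later change of oxidation level.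
- Against it: ring B is built from a squaric ester atom by atom although a cheap terpene phenol already contains it. The hindered ring A phenoxide must be introduced by addition–elimination on a vinylogous ester. In the next step the same aryloxide is a good leaving group, so the alkenyllithium can displace it by conjugate addition–elimination instead of adding to the carbonyl. Several steps are cryogenic organolithium operations.
- Comparison: the step count is similar. Alternative 2 offers the better oxygen differentiation, while the chosen route keeps ring B as a bought unit and uses the aryloxy group only as a spectator donor on a diene.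

**Alternative 3:** Ring A bonds C4–C5 and C2–C3 are disconnected. The aryloxymethyl isopropyl ketone A6, made from phenol 7 by O-alkylation with an α-bromoketone, would add as its enolate to 3-methylbut-3-en-2-one A7, and the methyl ketone would then condense onto the isopropyl ketone to give cyclohexenone A5. A5 is the conjugated double-bond isomer of 20 and would finish through the same dehydrogenation, methylation and acetal cleavage.
- For it: it reaches the oxidation level of 20 from 7 in two steps instead of four, with no titanium reagent, no nitroalkene and no Nef reaction. On step economy it is stronger than the chosen route.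
- Against it: A6 must enolize toward the aryloxy-bearing CH2 and not the isopropyl CH. A7 polymerizes readily under base. The ring closure is an aldol attack on an α-branched, α-aryloxy isopropyl ketone, a very hindered electrophile, and it competes with retro-Michael cleavage and with the alternative aldol of the isopropyl-side enolate onto the methyl ketone.
- Comparison: the chosen route offers a neutral, thermal ring formation whose orientation follows from the polarization of the two partners, and it avoids the hindered aldol closure.

Key step: step 11

## Route

**Step 1**
Reactants: 1 thymol (5-methyl-2-(propan-2-yl)phenol)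
Product: 2 4-bromo-5-methyl-2-(propan-2-yl)phenol
Conditions: NBS, MeCN, 0 °C → rt
Reagents that add atoms: N-bromosuccinimide, O=C1CCC(=O)N1Br
Why: Electrophilic aromatic bromination; the hydroxyl directs to its free para position, which is less hindered than the remaining ortho site between OH and CH3.

**Step 2**
Reactants: 2 4-bromo-5-methyl-2-(propan-2-yl)phenol
Product: 3 1-bromo-4-(methoxymethoxy)-2-methyl-5-(propan-2-yl)benzene
Conditions: MOMCl, iPr2NEt, CH2Cl2, 0 °C → 40 °C
Reagents that add atoms: chloromethyl methyl ether, COCCl
Why: O-alkylation of the phenol by the highly reactive α-chloro ether (Williamson-type); the acetal protects the phenol against base and organometallics and later serves as the directing group.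

**Step 3**
Reactants: 3 1-bromo-4-(methoxymethoxy)-2-methyl-5-(propan-2-yl)benzene
Product: 4 1-methoxy-4-(methoxymethoxy)-2-methyl-5-(propan-2-yl)benzene
Conditions: NaOMe (25% in MeOH), CuI (10 mol%), DMF, 110 °C
Reagents that add atoms: sodium methoxide, [Na+].[O-]C
Why: Ullmann-type copper-catalysed methoxylation of an unactivated aryl bromide; the acetal is stable to methoxide and the bromide has only one ortho substituent.

**Step 4**
Reactants: 4 1-methoxy-4-(methoxymethoxy)-2-methyl-5-(propan-2-yl)benzene
Product: 7 3-methoxy-6-(methoxymethoxy)-2-methyl-5-(propan-2-yl)phenol, via aryllithium 5 (not isolated), via dimethyl arylboronate 6 (not isolated)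
Conditions: n-BuLi, TMEDA, Et2O, 0 °C → rt; B(OMe)3, −78 °C → rt; 30% H2O2, aq NaOH, 0 °C → rt
Reagents that add atoms: hydrogen peroxide, OO
Why: Directed ortho-metalation; the chelating OCH2OCH3 group is the stronger director and its only free ortho C–H lies between it and CH3, while the other ring C–H is flanked by the weaker OCH3 director and the bulky isopropyl group. Borylation and alkaline peroxide oxidation (1,2-shift of aryl from boron to oxygen) then replace lithium by OH at the same carbon.

**Step 5**
Reactants: 8 diethyl 2-(propan-2-yl)propanedioate
Product: 9 2-(propan-2-yl)propanedioic acid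
Conditions: KOH, EtOH/H2O, reflux; then aq HCl, 0 °C
Reagents that add atoms: potassium hydroxide, [K+].[OH-]
Why: Saponification of both esters by acyl–oxygen cleavage; cold acidification avoids premature decarboxylation.

**Step 6**
Reactants: 9 2-(propan-2-yl)propanedioic acid
Product: 10 3-methyl-2-methylidenebutanoic acid
Conditions: (CH2O)n, Et2NH, EtOAc, reflux
Reagents that add atoms: formaldehyde (as paraformaldehyde), C=O
Why: Decarboxylative Mannich methylenation; the malonic acid adds to the iminium ion and the Mannich base loses CO2 and the amine to give the 2-substituted acrylic acid.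

**Step 7**
Reactants: 10 3-methyl-2-methylidenebutanoic acid; 7 3-methoxy-6-(methoxymethoxy)-2-methyl-5-(propan-2-yl)phenol
Product: 12 3-methoxy-6-(methoxymethoxy)-2-methyl-5-(propan-2-yl)phenyl 3-methyl-2-methylidenebutanoate, via acid chloride 11 (not isolated)
Conditions: (COCl)2, DMF (cat.), CH2Cl2, 0 °C → rt; then 7, Et3N, DMAP (cat.), BHT (cat.), CH2Cl2, 0 °C → rt
Reagents that add atoms: none
Why: Acid chloride formation followed by DMAP-catalysed acylation (nucleophilic acyl substitution); acylation reaches even a 2,6-disubstituted phenol, and the acid chloride has no α-hydrogen, so no ketene can form.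

**Step 8**
Reactants: 12 3-methoxy-6-(methoxymethoxy)-2-methyl-5-(propan-2-yl)phenyl 3-methyl-2-methylidenebutanoate
Product: 13 1-methoxy-4-(methoxymethoxy)-2-methyl-3-[(4-methyl-3-methylidenepent-1-en-2-yl)oxy]-5-(propan-2-yl)benzene
Conditions: Cp2TiMe2, toluene, 70 °C, dark; filtration through basic alumina
Reagents that add atoms: dimethyltitanocene, [CH3-].[CH3-].[Ti+4].c1cc[cH-]c1.c1cc[cH-]c1
Why: Petasis methylenation; Cp2TiMe2 loses methane on heating to give Cp2Ti=CH2, which adds across the ester carbonyl and fragments to the enol ether and Cp2TiO. The medium is free of acid, conjugated esters are known to give 2-oxy-1,3-dienes, and the 1,1-disubstituted alkene can only undergo degenerate exchange with the methylidene.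

**Step 9**
Reactants: 14 nitromethane; 15 acetaldehyde
Product: 16 1-nitropropan-2-ol (racemic)
Conditions: NaOH (cat.), H2O/MeOH, 0 °C → rt, excess 14; AcOH quench
Reagents that add atoms: none
Why: Henry (nitroaldol) addition of the nitronate to the aldehyde; excess nitromethane suppresses double addition, and the new stereocentre is racemic and removed in the next step.

**Step 10**
Reactants: 16 1-nitropropan-2-ol
Product: 17 (E)-1-nitroprop-1-ene
Conditions: phthalic anhydride, 150–180 °C, reduced pressure, product distilled from the melt
Reagents that add atoms: none
Why: Dehydration through the hydrogen phthalate ester with β-elimination toward the acidic carbon next to nitro; the E isomer is the thermodynamically favoured product and is removed by distillation as it forms.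

**Step 11 (key step)**
Reactants: 13 1-methoxy-4-(methoxymethoxy)-2-methyl-3-[(4-methyl-3-methylidenepent-1-en-2-yl)oxy]-5-(propan-2-yl)benzene; 17 (E)-1-nitroprop-1-ene
Product: 18 1-methoxy-4-(methoxymethoxy)-2-methyl-3-{[5-methyl-4-nitro-2-(propan-2-yl)cyclohex-1-en-1-yl]oxy}-5-(propan-2-yl)benzene (racemic; methyl and nitro trans)
Conditions: 17 (3 equiv), BHT (5 mol%), toluene, 100 °C, sealed tube
Reagents that add atoms: none
Why: Thermal, concerted but asynchronous (4+2) cycloaddition between the s-cis diene 13 (HOMO) and nitroalkene 17 (LUMO); the closest known reaction type is the Diels–Alder reaction of 2-alkoxy-, 2-silyloxy- and 2-aryloxy-1,3-dienes with nitroalkenes used as ketene equivalents. The aryloxy oxygen places the largest HOMO coefficient on the CH2 attached to the oxygen-bearing carbon and the LUMO of 17 is largest at the methyl-bearing β-carbon, so these carbons join (ring A bond C5–C6) and the nitro carbon bonds to the other terminus (bond C1–C2). Ring A is thereby closed as a six-membered ring in a suprafacial–suprafacial cycloaddition in which both σ-bonds form in one step, with nitro on C1 para to the O-aryl on C4 and methyl on C6. The new stereocentres C1 and C6 are fixed relative to each other by the E geometry of 17, which is carried over suprafacially to a trans arrangement; the diene termini are unsubstituted, so there is no endo/exo question, and 18 forms as a racemate. The selectivity the step needs is regioselectivity, para over meta; it is secured by the oxygen donor on C2 of the diene, which outweighs the weak alkyl donor on C3, and by the nitro group, which dominates the methyl group in polarizing 17. Lewis acids are left out because they would make 17 react as a heterodiene with the enol ether and would endanger the enol ether and the acetal, and BHT limits polymerization of 17. Both stereocentres are erased later, so their ratio has no consequence for the route.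

**Step 12**
Reactants: 18 1-methoxy-4-(methoxymethoxy)-2-methyl-3-{[5-methyl-4-nitro-2-(propan-2-yl)cyclohex-1-en-1-yl]oxy}-5-(propan-2-yl)benzene
Product: 20 4-[3-methoxy-6-(methoxymethoxy)-2-methyl-5-(propan-2-yl)phenoxy]-6-methyl-3-(propan-2-yl)cyclohex-3-en-1-one (racemic), via potassium nitronate 19 (not isolated)
Conditions: K2CO3, 30% H2O2, MeOH, 0 °C → rt
Reagents that add atoms: hydrogen peroxide, OO
Why: Oxidative Nef reaction in base; the nitronate carbon is oxygenated by the peroxide and the resulting α-hydroxy nitro compound loses nitrite to give the ketone. The medium stays basic, so the aryl enol ether and the acetal are not hydrolysed, and the electron-rich enol ether is inert to the nucleophilic hydroperoxide anion.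

**Step 13**
Reactants: 20 4-[3-methoxy-6-(methoxymethoxy)-2-methyl-5-(propan-2-yl)phenoxy]-6-methyl-3-(propan-2-yl)cyclohex-3-en-1-one
Product: 21 4-[3-methoxy-6-(methoxymethoxy)-2-methyl-5-(propan-2-yl)phenoxy]-2-methyl-5-(propan-2-yl)phenol
Conditions: DDQ (1.1 equiv), 1,4-dioxane (dry), rt
Reagents that add atoms: none
Why: Quinone dehydrogenation; 20 enolizes easily because C2–H2 is both α to the carbonyl and allylic to the enol ether, and the resulting hydroxy(aryloxy)cyclohexadiene gives up hydride and a proton to DDQ, with aromatization as the driving force. One equivalent at room temperature in a dry, non-nucleophilic solvent should spare the benzylic C–H bonds and the acetal.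

**Step 14**
Reactants: 21 4-[3-methoxy-6-(methoxymethoxy)-2-methyl-5-(propan-2-yl)phenoxy]-2-methyl-5-(propan-2-yl)phenol
Product: 22 1-methoxy-3-[4-methoxy-5-methyl-2-(propan-2-yl)phenoxy]-4-(methoxymethoxy)-2-methyl-5-(propan-2-yl)benzene
Conditions: MeI, K2CO3, acetone, reflux
Reagents that add atoms: iodomethane, CI
Why: Williamson ether synthesis (SN2 of the phenoxide on iodomethane); the ring B oxygen is still an acetal, so only the ring A phenol is methylated.

**Step 15**
Reactants: 22 1-methoxy-3-[4-methoxy-5-methyl-2-(propan-2-yl)phenoxy]-4-(methoxymethoxy)-2-methyl-5-(propan-2-yl)benzene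
Product: 23 4-methoxy-2-[4-methoxy-5-methyl-2-(propan-2-yl)phenoxy]-3-methyl-6-(propan-2-yl)phenol
Conditions: HCl (3 M aq), MeOH, 50 °C
Reagents that add atoms: none
Why: Acid-catalysed cleavage of the aryl methoxymethyl acetal through an oxocarbenium ion that is captured by methanol; the diaryl ether and the aryl methyl ethers are inert to dilute acid at this temperature.

## Compound list

1 | thymol, 5-methyl-2-(propan-2-yl)phenol | Cc1ccc(C(C)C)c(O)c1 | starting material
2 | 4-bromo-5-methyl-2-(propan-2-yl)phenol | Cc1cc(O)c(C(C)C)cc1Br | intermediate
3 | 1-bromo-4-(methoxymethoxy)-2-methyl-5-(propan-2-yl)benzene | Cc1cc(OCOC)c(C(C)C)cc1Br | intermediate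
4 | 1-methoxy-4-(methoxymethoxy)-2-methyl-5-(propan-2-yl)benzene | Cc1cc(OCOC)c(C(C)C)cc1OC | intermediate
5 | [3-methoxy-6-(methoxymethoxy)-2-methyl-5-(propan-2-yl)phenyl]lithium | Cc1c([Li])c(OCOC)c(C(C)C)cc1OC | intermediate (not isolated)
6 | dimethyl [3-methoxy-6-(methoxymethoxy)-2-methyl-5-(propan-2-yl)phenyl]boronate | Cc1c(B(OC)OC)c(OCOC)c(C(C)C)cc1OC | intermediate (not isolated)
7 | 3-methoxy-6-(methoxymethoxy)-2-methyl-5-(propan-2-yl)phenol | Cc1c(O)c(OCOC)c(C(C)C)cc1OC | intermediate
8 | diethyl 2-(propan-2-yl)propanedioate | CCOC(=O)C(C(C)C)C(=O)OCC | starting material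
9 | 2-(propan-2-yl)propanedioic acid | CC(C)C(C(=O)O)C(=O)O | intermediate
10 | 3-methyl-2-methylidenebutanoic acid | C=C(C(C)C)C(=O)O | intermediate
11 | 3-methyl-2-methylidenebutanoyl chloride | C=C(C(C)C)C(=O)Cl | intermediate (not isolated)
12 | 3-methoxy-6-(methoxymethoxy)-2-methyl-5-(propan-2-yl)phenyl 3-methyl-2-methylidenebutanoate | C=C(C(C)C)C(=O)Oc1c(C)c(OC)cc(C(C)C)c1OCOC | intermediate
13 | 1-methoxy-4-(methoxymethoxy)-2-methyl-3-[(4-methyl-3-methylidenepent-1-en-2-yl)oxy]-5-(propan-2-yl)benzene | C=C(Oc1c(C)c(OC)cc(C(C)C)c1OCOC)C(=C)C(C)C | intermediate
14 | nitromethane | C[N+](=O)[O-] | starting material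
15 | acetaldehyde | CC=O | starting material
16 | 1-nitropropan-2-ol, racemic | CC(O)C[N+](=O)[O-] | intermediate
17 | (E)-1-nitroprop-1-ene | C/C=C/[N+](=O)[O-] | intermediate
18 | 1-methoxy-4-(methoxymethoxy)-2-methyl-3-{[5-methyl-4-nitro-2-(propan-2-yl)cyclohex-1-en-1-yl]oxy}-5-(propan-2-yl)benzene, racemic trans, one enantiomer drawn | C[C@@H]1CC(Oc2c(C)c(OC)cc(C(C)C)c2OCOC)=C(C(C)C)C[C@H]1[N+](=O)[O-] | intermediate
19 | potassium nitronate of 18 (aci-nitro salt at C1 of the cyclohexene), racemic | CC1CC(Oc2c(C)c(OC)cc(C(C)C)c2OCOC)=C(C(C)C)CC1=[N+]([O-])[O-].[K+] | intermediate (not isolated)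
20 | 4-[3-methoxy-6-(methoxymethoxy)-2-methyl-5-(propan-2-yl)phenoxy]-6-methyl-3-(propan-2-yl)cyclohex-3-en-1-one, racemic | CC1CC(Oc2c(C)c(OC)cc(C(C)C)c2OCOC)=C(C(C)C)CC1=O | intermediate
21 | 4-[3-methoxy-6-(methoxymethoxy)-2-methyl-5-(propan-2-yl)phenoxy]-2-methyl-5-(propan-2-yl)phenol | Cc1cc(Oc2c(C)c(OC)cc(C(C)C)c2OCOC)c(C(C)C)cc1O | intermediate
22 | 1-methoxy-3-[4-methoxy-5-methyl-2-(propan-2-yl)phenoxy]-4-(methoxymethoxy)-2-methyl-5-(propan-2-yl)benzene | COc1cc(C(C)C)c(Oc2c(C)c(OC)cc(C(C)C)c2OCOC)cc1C | intermediate
23 | 4-methoxy-2-[4-methoxy-5-methyl-2-(propan-2-yl)phenoxy]-3-methyl-6-(propan-2-yl)phenol | COc1cc(C(C)C)c(Oc2c(C)c(OC)cc(C(C)C)c2O)cc1C | target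

## Step count and least certain steps

Total step count: 15. Longest linear sequence: 11 steps from thymol 1 (steps 1, 2, 3, 4, 7, 8, 11, 12, 13, 14, 15).

**Step 11 (key step).** The most likely failure is erosion of regioselectivity or a stalled cycloaddition. The aryloxy group is a weaker donor than an alkoxy or silyloxy group and is opposed by the isopropyl group on C3, and the β-methyl group makes 17 less reactive than nitroethylene. Prolonged heating then favours polymerization of 17 or hetero-cycloaddition of the nitroalkene across the enol ether. The fallback gives up building ring A and forms the diaryl ether by copper catalysis. It sets out from phenol 7. Purchased 2-methoxy-1-methyl-4-(propan-2-yl)benzene F1 is iodinated para to its methoxy group (NIS, TFA cat., MeCN) to give 1-iodo-4-methoxy-5-methyl-2-(propan-2-yl)benzene F2. Ullmann coupling of 7 with F2 (CuI, picolinic acid, K3PO4, DMSO, 100 °C) should give 22 directly, where the route is rejoined before the final deprotection.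

**Step 8.** Incomplete methylenation of the hindered aryl ester, or hydrolysis of the very acid-sensitive dienyl ether during isolation, is the likely problem. The fallback builds the enol ether from a ketone and sets out from phenol 7. O-alkylation with purchased 1-bromo-3-methylbutan-2-one F3 (K2CO3, acetone) gives 1-[3-methoxy-6-(methoxymethoxy)-2-methyl-5-(propan-2-yl)phenoxy]-3-methylbutan-2-one F4, the same ketone as A6. Mannich-type α-methylenation at the aryloxy-bearing CH2 (aqueous formaldehyde, diisopropylammonium trifluoroacetate, THF, reflux) gives 2-[3-methoxy-6-(methoxymethoxy)-2-methyl-5-(propan-2-yl)phenoxy]-4-methylpent-1-en-3-one F5. Wittig methylenation of its ketone (Ph3P=CH2, THF) returns to diene 13.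

**Step 12.** The β,γ-unsaturated ketone may drift into conjugation under carbonate, after which the hydroperoxide anion can epoxidize the enone (Weitz–Scheffer), or the nitronate oxidation may remain incomplete. The fallback is reductive and sets out from 18. Reduction of the secondary nitro group with SnCl2, PhSH and Et3N in MeCN should stop at the oxime, 4-[3-methoxy-6-(methoxymethoxy)-2-methyl-5-(propan-2-yl)phenoxy]-6-methyl-3-(propan-2-yl)cyclohex-3-en-1-one oxime F6. Deoximation with aqueous TiCl3 buffered by NH4OAc near pH 6 would return to ketone 20 without strong acid or an oxidant.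

**Step 13.** Over-oxidation of the product, a para-aryloxyphenol that a quinone oxidant can carry on to a quinone with loss of ring B, is the main concern. Benzylic oxidation on ring B and hydrolysis of the enol ether by the acidic hydroquinone before aromatization are also possible. The fallback sets out from 20. Silylation of the extended enolate (KHMDS, TBSCl, THF, −78 °C) gives the dienol ether tert-butyl({4-[3-methoxy-6-(methoxymethoxy)-2-methyl-5-(propan-2-yl)phenoxy]-6-methyl-3-(propan-2-yl)cyclohexa-1,3-dien-1-yl}oxy)dimethylsilane F7. This cyclohexadiene is dehydrogenated catalytically over palladium on carbon (Pd/C) with 3,3-dimethylbut-1-ene as hydrogen acceptor in toluene at 80 °C to the aryl silyl ether tert-butyl{4-[3-methoxy-6-(methoxymethoxy)-2-methyl-5-(propan-2-yl)phenoxy]-2-methyl-5-(propan-2-yl)phenoxy}dimethylsilane F8. TBAF in THF then returns to phenol 21, and the phenol is never exposed to an oxidant.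

## Further compounds

F1 | step 11 | 2-methoxy-1-methyl-4-(propan-2-yl)benzene (carvacrol methyl ether, purchased) | COc1cc(C(C)C)ccc1C
F2 | step 11 | 1-iodo-4-methoxy-5-methyl-2-(propan-2-yl)benzene | COc1cc(C(C)C)c(I)cc1C
F3 | step 8 | 1-bromo-3-methylbutan-2-one (purchased) | CC(C)C(=O)CBr
F4 | step 8 | 1-[3-methoxy-6-(methoxymethoxy)-2-methyl-5-(propan-2-yl)phenoxy]-3-methylbutan-2-one | CC(C)C(=O)COc1c(C)c(OC)cc(C(C)C)c1OCOC
F5 | step 8 | 2-[3-methoxy-6-(methoxymethoxy)-2-methyl-5-(propan-2-yl)phenoxy]-4-methylpent-1-en-3-one | C=C(Oc1c(C)c(OC)cc(C(C)C)c1OCOC)C(=O)C(C)C
F6 | step 12 | 4-[3-methoxy-6-(methoxymethoxy)-2-methyl-5-(propan-2-yl)phenoxy]-6-methyl-3-(propan-2-yl)cyclohex-3-en-1-one oxime, racemic, oxime geometry not defined | CC1CC(Oc2c(C)c(OC)cc(C(C)C)c2OCOC)=C(C(C)C)CC1=NO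
F7 | step 13 | tert-butyl({4-[3-methoxy-6-(methoxymethoxy)-2-methyl-5-(propan-2-yl)phenoxy]-6-methyl-3-(propan-2-yl)cyclohexa-1,3-dien-1-yl}oxy)dimethylsilane, racemic | CC1CC(Oc2c(C)c(OC)cc(C(C)C)c2OCOC)=C(C(C)C)C=C1O[Si](C)(C)C(C)(C)C
F8 | step 13 | tert-butyl{4-[3-methoxy-6-(methoxymethoxy)-2-methyl-5-(propan-2-yl)phenoxy]-2-methyl-5-(propan-2-yl)phenoxy}dimethylsilane | Cc1cc(Oc2c(C)c(OC)cc(C(C)C)c2OCOC)c(C(C)C)cc1O[Si](C)(C)C(C)(C)C
A1 | alternative 1 | 4,4-dimethoxy-2-[4-methoxy-5-methyl-2-(propan-2-yl)phenoxy]-3-methyl-6-(propan-2-yl)cyclohexa-2,5-dien-1-one | COC1(OC)C=C(C(C)C)C(=O)C(Oc2cc(C)c(OC)cc2C(C)C)=C1C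
A2 | alternative 1 | 2-[4-methoxy-5-methyl-2-(propan-2-yl)phenoxy]-3-methyl-6-(propan-2-yl)phenol | Cc1ccc(C(C)C)c(O)c1Oc1cc(C)c(OC)cc1C(C)C
A3 | alternative 2 | 3-[4-methoxy-5-methyl-2-(propan-2-yl)phenoxy]-2-methyl-5-(propan-2-yl)-4-(triethylsilyloxy)phenol | CC[Si](CC)(CC)Oc1c(C(C)C)cc(O)c(C)c1Oc1cc(C)c(OC)cc1C(C)C
A4 | alternative 2 | 3-[4-methoxy-5-methyl-2-(propan-2-yl)phenoxy]-2-methyl-4-(3-methylbut-1-en-2-yl)-4-(triethylsilyloxy)cyclobut-2-en-1-one, racemic | C=C(C(C)C)C1(O[Si](CC)(CC)CC)C(Oc2cc(C)c(OC)cc2C(C)C)=C(C)C1=O
A5 | alternative 3 | 4-[5-methoxy-2-(methoxymethoxy)-6-methyl-3-(propan-2-yl)phenoxy]-6-methyl-3-(propan-2-yl)cyclohex-2-en-1-one, racemic mixture of diastereomers | CC1CC(Oc2c(C)c(OC)cc(C(C)C)c2OCOC)C(C(C)C)=CC1=O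
A6 | alternative 3 | 1-[3-methoxy-6-(methoxymethoxy)-2-methyl-5-(propan-2-yl)phenoxy]-3-methylbutan-2-one | CC(C)C(=O)COc1c(C)c(OC)cc(C(C)C)c1OCOC
A7 | alternative 3 | 3-methylbut-3-en-2-one | CC(=O)C(C)=C
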